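The ring C' of the 2,3-trans unit is closed last, by cutting the synthesis at the O1'–C2' bond: phenoxide O1' adds to a para-quinone methide at C2'. This exploits C2' carrying the 4-hydroxyphenyl ring B', whose para oxygen makes the O1'–C2' bond reversible, so C2' settles trans to O3' while the all-cis unit, with ring B benzylated, stays closed. One fluoride treatment unmasks both phenols, expels the leaving group, closes ring C' and sets C2'. The precursor is the protected all-cis flavan-4-ol etherified at O4 with an open C4'–C3'–C2' chain: C4' and C3' set, O2'/O3' tied as a cyclic carbonate, O1' and the ring B' oxygen silylated.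

Key step: step 18

Remarks on the chemistry
- Flavan locants are used. Unprimed locants and rings A, B, C belong to the all-cis (2R,3R,4R) unit; primed locants and rings A', B', C' to the 2,3-trans (2S,3R,4R) unit. These descriptors were re-derived from the target SMILES. In open-chain intermediates the same spatial arrangement can carry another CIP letter; the names give the descriptor valid for each compound.
- The two units have the same configuration at C3 and C4 and differ only at C2. One open-chain triad (O2/O3 syn, O3/O4 anti) therefore serves both: closure at the aryl carbon (retention at C2) gives the all-cis ring, closure at C2' through the quinone methide gives the trans ring.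
- Precursor design: C4' is fixed by a ligand-controlled etherification and C3' by a dihydroxylation, so the key step has only C2' to settle. The leaving group at C2' is the cyclic carbonate of the O2'/O3' diol: the two hydroxyls need not be told apart, the tethered carbonate can re-add to the quinone methide, and O3' emerges free, leaving one alkyl benzyl ether for the end. No Lewis or Brønsted acid is used once the acid-labile C4–O–C4' ether exists.
- The phosphoramidite in step 14 is (Sa,Sc,Sc)-O,O'-(1,1'-binaphthalene-2,2'-diyl) N,N-bis(1-phenylethyl)phosphoramidite.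
- Assumed commercial: 1, 4, 8, 11, 12, 14, 24.

Step 1
Reactants: 1 2,3,4-trihydroxybenzaldehyde
Product: 2 3,4-bis(benzyloxy)-2-hydroxybenzaldehyde
Conditions: BnBr (2.1 equiv), K2CO3 (2.2 equiv), DMF, 0 °C → rt
Reagents that add atoms: benzyl bromide, BrCc1ccccc1
Why: Williamson etherification in which the 2-hydroxyl, hydrogen-bonded to the formyl group and flanked on both sides, is the least acidic and least accessible, so two equivalents of benzyl bromide should take the 4- and 3-hydroxyls first.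

Step 2
Reactants: 2 3,4-bis(benzyloxy)-2-hydroxybenzaldehyde
Product: 3 3,4-bis(benzyloxy)-2-(tert-butyldimethylsilyloxy)benzaldehyde
Conditions: TBSCl, imidazole, DMF, rt
Reagents that add atoms: tert-butyldimethylsilyl chloride, C[Si](C)(Cl)C(C)(C)C
Why: Imidazole-promoted O-silylation of the remaining phenol gives the fluoride-labile mask for the future O1'; no stereocentre is formed.

Step 3
Reactants: 3 3,4-bis(benzyloxy)-2-(tert-butyldimethylsilyloxy)benzaldehyde; 4 ethyl (triphenylphosphoranylidene)acetate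
Product: 5 ethyl (E)-3-[3,4-bis(benzyloxy)-2-(tert-butyldimethylsilyloxy)phenyl]prop-2-enoate
Conditions: toluene, 80 °C
Reagents that add atoms: none
Why: Wittig olefination with a stabilised ylide runs under neutral conditions that spare the aryl silyl ether and should give the E-enoate.

Step 4
Reactants: 5 ethyl (E)-3-[3,4-bis(benzyloxy)-2-(tert-butyldimethylsilyloxy)phenyl]prop-2-enoate
Product: 6 (E)-3-[3,4-bis(benzyloxy)-2-(tert-butyldimethylsilyloxy)phenyl]prop-2-en-1-ol
Conditions: i-Bu2AlH (2.2 equiv), CH2Cl2, −78 °C; aq Rochelle salt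
Reagents that add atoms: none
Why: 1,2-Reduction of the unsaturated ester by the aluminium hydride gives the allylic alcohol without touching the alkene, the benzyl ethers or the aryl silyl ether.

Step 5
Reactants: 6 (E)-3-[3,4-bis(benzyloxy)-2-(tert-butyldimethylsilyloxy)phenyl]prop-2-en-1-ol
Product: 7 tert-butyl (E)-3-[3,4-bis(benzyloxy)-2-(tert-butyldimethylsilyloxy)phenyl]prop-2-en-1-yl carbonate
Conditions: Boc2O, DMAP (cat.), CH2Cl2, 0 °C
Reagents that add atoms: di-tert-butyl dicarbonate, CC(C)(C)OC(=O)OC(=O)OC(C)(C)C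
Why: DMAP-catalysed O-acylation of the primary allylic alcohol gives the tert-butyl carbonate, a leaving group whose tert-butoxide by-product does not compete as a nucleophile in step 14.

Step 6
Reactants: 8 3-fluorobenzene-1,2-diol
Product: 9 1,2-bis(benzyloxy)-3-fluorobenzene
Conditions: BnBr, K2CO3, DMF, rt
Reagents that add atoms: benzyl bromide, BrCc1ccccc1
Why: Twofold Williamson etherification of the catechol; no selectivity is required.

Step 7
Reactants: 9 1,2-bis(benzyloxy)-3-fluorobenzene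
Product: 10 1-bromo-3,4-bis(benzyloxy)-2-fluorobenzene
Conditions: NBS, MeCN, 0 °C → rt
Reagents that add atoms: N-bromosuccinimide, O=C1CCC(=O)N1Br
Why: Electrophilic aromatic bromination should go para to the unhindered benzyloxy group at C1, the position that is also ortho to fluorine, since the flanked C2 ether is the weaker donor and the carbon meta to fluorine is the most deactivated.

Step 8
Reactants: 11 (S)-4-benzyl-1,3-oxazolidin-2-one; 12 (benzyloxy)acetyl chloride
Product: 13 (S)-4-benzyl-3-[(benzyloxy)acetyl]-1,3-oxazolidin-2-one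
Conditions: n-BuLi, THF, −78 °C; then 12
Reagents that add atoms: none
Why: N-Acylation of the lithiated oxazolidinone by the acid chloride gives the glycolyl imide and leaves the auxiliary stereocentre untouched.

Step 9
Reactants: 13 (S)-4-benzyl-3-[(benzyloxy)acetyl]-1,3-oxazolidin-2-one; 14 4-(benzyloxy)benzaldehyde
Product: 16 (S)-4-benzyl-3-[(2S,3R)-2-(benzyloxy)-3-[4-(benzyloxy)phenyl]-3-hydroxypropanoyl]-1,3-oxazolidin-2-one, via dibutylboron Z-enolate 15 (not isolated)
Conditions: Bu2BOTf, Et3N, CH2Cl2, −78 → 0 °C; 14, −78 → 0 °C; H2O2, pH 7 buffer, MeOH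
Reagents that add atoms: none
Why: Evans boron aldol reaction in which the Z-enolate reacts through a Zimmerman–Traxler chair on the face away from the auxiliary benzyl group, which should set the future C3 and C2 together as the syn (2S,3R) adduct.

Step 10
Reactants: 16 (S)-4-benzyl-3-[(2S,3R)-2-(benzyloxy)-3-[4-(benzyloxy)phenyl]-3-hydroxypropanoyl]-1,3-oxazolidin-2-one
Product: 17 (2S,3R)-2-(benzyloxy)-3-[4-(benzyloxy)phenyl]-3-hydroxy-N-methoxy-N-methylpropanamide
Conditions: MeNH(OMe)·HCl, AlMe3, CH2Cl2, 0 °C → rt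
Reagents that add atoms: N,O-dimethylhydroxylamine hydrochloride, CNOC.Cl
Why: Aluminium amide transamidation of the β-hydroxy imide (Weinreb amide formation) releases the auxiliary without touching either stereocentre.

Step 11
Reactants: 17 (2S,3R)-2-(benzyloxy)-3-[4-(benzyloxy)phenyl]-3-hydroxy-N-methoxy-N-methylpropanamide; 10 1-bromo-3,4-bis(benzyloxy)-2-fluorobenzene
Product: 19 (2S,3R)-2-(benzyloxy)-1-[3,4-bis(benzyloxy)-2-fluorophenyl]-3-[4-(benzyloxy)phenyl]-3-hydroxypropan-1-one, via aryllithium 18 (not isolated)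
Conditions: 10, n-BuLi, THF, −78 °C; 17 (pre-treated with i-PrMgCl, 1.0 equiv), −78 → −40 °C; aq NH4Cl
Reagents that add atoms: none
Why: Bromine–lithium exchange gives the aryllithium, kept cold so that loss of LiF is slow, and its addition to the Weinreb amide (hydroxyl masked as the magnesium alkoxide) stops at the chelated tetrahedral adduct, so the ketone should form on work-up with both stereocentres intact.

Step 12
Reactants: 19 (2S,3R)-2-(benzyloxy)-1-[3,4-bis(benzyloxy)-2-fluorophenyl]-3-[4-(benzyloxy)phenyl]-3-hydroxypropan-1-one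
Product: 20 (1R,2S,3R)-2-(benzyloxy)-1-[3,4-bis(benzyloxy)-2-fluorophenyl]-3-[4-(benzyloxy)phenyl]propane-1,3-diol
Conditions: Me4NBH(OAc)3, MeCN/AcOH, −30 °C
Reagents that add atoms: none
Why: Evans–Saksena hydroxyl-directed reduction, in which the acetoxyborohydride bound to the C3 hydroxyl delivers hydride intramolecularly through a chair, should give the 1,3-anti diol and so set the future C4 with O4 anti to O3 in the chain (cis in the ring).

Step 13
Reactants: 20 (1R,2S,3R)-2-(benzyloxy)-1-[3,4-bis(benzyloxy)-2-fluorophenyl]-3-[4-(benzyloxy)phenyl]propane-1,3-diol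
Product: 21 (2R,3R,4R)-3,7,8-tris(benzyloxy)-2-[4-(benzyloxy)phenyl]chroman-4-ol
Conditions: KN(SiMe3)2 (2.2 equiv), THF/DMPU, 0 → 60 °C
Reagents that add atoms: none
Why: Intramolecular nucleophilic aromatic substitution of fluoride by the benzylic alkoxide closes ring C at the aryl carbon, so C2 keeps its configuration and the syn/anti triad becomes the all-cis ring; the fluorine has no ortho hydrogen (no aryne), the meta benzyloxy group activates it inductively, and the C4 alkoxide cannot reach it.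

Step 14
Reactants: 21 (2R,3R,4R)-3,7,8-tris(benzyloxy)-2-[4-(benzyloxy)phenyl]chroman-4-ol; 7 tert-butyl (E)-3-[3,4-bis(benzyloxy)-2-(tert-butyldimethylsilyloxy)phenyl]prop-2-en-1-yl carbonate
Product: 23 (2R,3R,4R)-3,7,8-tris(benzyloxy)-2-[4-(benzyloxy)phenyl]-4-{[(1S)-1-[3,4-bis(benzyloxy)-2-(tert-butyldimethylsilyloxy)phenyl]prop-2-en-1-yl]oxy}chromane, via copper alkoxide 22 (not isolated)
Conditions: 21, n-BuLi then CuI, THF, 0 °C; 7, [Ir(cod)Cl]2 (2 mol%), (Sa,Sc,Sc)-phosphoramidite (4 mol%), THF, rt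
Reagents that add atoms: none
Why: Iridium-catalysed branched-selective asymmetric allylic etherification, in which the copper alkoxide attacks the aryl-bearing terminus of the allyl–iridium intermediate anti to the metal, so the ligand and not the chiral alkoxide should fix C4' (S here, the arrangement that is 4'R in the flavan, by the established sense of induction for aryl allyl carbonates), with any C4' epimer a separable diastereomer and C4 of 21 untouched because only its oxygen reacts.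

Step 15
Reactants: 23 (2R,3R,4R)-3,7,8-tris(benzyloxy)-2-[4-(benzyloxy)phenyl]-4-{[(1S)-1-[3,4-bis(benzyloxy)-2-(tert-butyldimethylsilyloxy)phenyl]prop-2-en-1-yl]oxy}chromane; 24 tert-butyldimethyl(4-vinylphenoxy)silane
Product: 25 (2R,3R,4R)-3,7,8-tris(benzyloxy)-2-[4-(benzyloxy)phenyl]-4-{[(1S,2E)-1-[3,4-bis(benzyloxy)-2-(tert-butyldimethylsilyloxy)phenyl]-3-[4-(tert-butyldimethylsilyloxy)phenyl]prop-2-en-1-yl]oxy}chromane
Conditions: 24 (3 equiv), second-generation Hoveyda–Grubbs catalyst RuCl2(H2IMes)(=CHC6H4-2-Oi-Pr) (5 mol%), CH2Cl2, 40 °C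
Reagents that add atoms: none
Why: Olefin cross-metathesis between the hindered secondary allylic ether, which homodimerises slowly, and an excess of the styrene should give the thermodynamically favoured E-alkene.

Step 16
Reactants: 25 (2R,3R,4R)-3,7,8-tris(benzyloxy)-2-[4-(benzyloxy)phenyl]-4-{[(1S,2E)-1-[3,4-bis(benzyloxy)-2-(tert-butyldimethylsilyloxy)phenyl]-3-[4-(tert-butyldimethylsilyloxy)phenyl]prop-2-en-1-yl]oxy}chromane
Product: 26 (2R,3R,4R)-3,7,8-tris(benzyloxy)-2-[4-(benzyloxy)phenyl]-4-{[(1R,2S,3R)-1-[3,4-bis(benzyloxy)-2-(tert-butyldimethylsilyloxy)phenyl]-2,3-dihydroxy-3-[4-(tert-butyldimethylsilyloxy)phenyl]propyl]oxy}chromane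
Conditions: OsO4 (2 mol%), (DHQD)2PHAL (5 mol%), NMO, acetone/H2O, 0 °C
Reagents that add atoms: N-methylmorpholine N-oxide, C[N+]1([O-])CCOCC1; water, O
Why: Osmium-catalysed syn-dihydroxylation (Sharpless ligand, Upjohn reoxidant, neutral medium for the aryl silyl ethers) in which the usual attack anti to the allylic C4'–O bond and the face preferred by the DHQD ligand coincide, which should set C3' with O3' anti to O4' and, by syn addition, C2' as (R).

Step 17
Reactants: 26 (2R,3R,4R)-3,7,8-tris(benzyloxy)-2-[4-(benzyloxy)phenyl]-4-{[(1R,2S,3R)-1-[3,4-bis(benzyloxy)-2-(tert-butyldimethylsilyloxy)phenyl]-2,3-dihydroxy-3-[4-(tert-butyldimethylsilyloxy)phenyl]propyl]oxy}chromane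
Product: 27 (2R,3R,4R)-3,7,8-tris(benzyloxy)-2-[4-(benzyloxy)phenyl]-4-{(R)-[3,4-bis(benzyloxy)-2-(tert-butyldimethylsilyloxy)phenyl][(4R,5R)-2-oxo-5-[4-(tert-butyldimethylsilyloxy)phenyl]-1,3-dioxolan-4-yl]methoxy}chromane
Conditions: 1,1'-carbonyldiimidazole, DMAP (cat.), CH2Cl2, rt
Reagents that add atoms: 1,1'-carbonyldiimidazole, O=C(n1ccnc1)n1ccnc1
Why: Carbonylation of the syn-1,2-diol gives the trans-disubstituted cyclic carbonate under non-acidic conditions, which protects O3' and turns O2' into a leaving group in one operation without touching a stereocentre.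

Step 18
Reactants: 27 (2R,3R,4R)-3,7,8-tris(benzyloxy)-2-[4-(benzyloxy)phenyl]-4-{(R)-[3,4-bis(benzyloxy)-2-(tert-butyldimethylsilyloxy)phenyl][(4R,5R)-2-oxo-5-[4-(tert-butyldimethylsilyloxy)phenyl]-1,3-dioxolan-4-yl]methoxy}chromane
Product: 29 (2R,3R,4R)-3,7,8-tris(benzyloxy)-2-[4-(benzyloxy)phenyl]-4-{[(2S,3R,4R)-7,8-bis(benzyloxy)-3-hydroxy-2-(4-hydroxyphenyl)chroman-4-yl]oxy}chromane, via para-quinone methide 28 (not isolated)
Conditions: Bu4NF (3 equiv, dried over 4 Å sieves), THF, 0 °C → rt (40 °C if equilibration is slow); aq NH4Cl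
Reagents that add atoms: none
Why: Fluoride cleaves both aryl silyl ethers; the 4-oxidophenyl group of ring B' then expels the C2' carbonate oxygen by 1,6-elimination to give the para-quinone methide 28, and phenoxide O1' adds to its exocyclic carbon, forming O1'–C2' and ring C'. The closest known reaction type is the fluoride-induced 1,6-elimination of 4-silyloxybenzyl esters and carbonates with intramolecular oxa-Michael capture, together with the base epimerisation of 2-(4-hydroxyphenyl)flavans through the same intermediate. Ring C' closes in 6-exo-trig mode. C2' is the only new stereocentre and is controlled by the existing C3' and C4' centres under thermodynamic control: while the ring B' oxygen is free the addition is reversible, so C2' should settle with the aryl group and O3' equatorial (trans) and O4' pseudo-axial away from the C5' hydrogen, and the (R) configuration of C2' in 27 would give the same isomer even by direct invertive displacement. The step needs chemoselectivity between the two halves, secured because only ring B' carries a silyl-masked oxygen while ring B of the all-cis half stays benzylated and cannot open, and it needs the quinone methide to survive until O1' is free, secured by the tethered carbonate (or the O3' alkoxide after loss of CO2) re-adding reversibly. Aqueous NH4Cl work-up then releases CO2 from the O3' carbonate half-ester and leaves the free 3'-hydroxyl.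

Step 19
Reactants: 29 (2R,3R,4R)-3,7,8-tris(benzyloxy)-2-[4-(benzyloxy)phenyl]-4-{[(2S,3R,4R)-7,8-bis(benzyloxy)-3-hydroxy-2-(4-hydroxyphenyl)chroman-4-yl]oxy}chromane
Product: 30 (2R,3R,4R)-2-(4-hydroxyphenyl)-4-{[(2S,3R,4R)-3,7,8-trihydroxy-2-(4-hydroxyphenyl)chroman-4-yl]oxy}chromane-3,7,8-triol
Conditions: H2 (1 atm), Pd(OH)2/C, THF/MeOH, rt
Reagents that add atoms: none
Why: Hydrogenolysis of the five aryl benzyl ethers and the one alkyl benzyl ether under neutral conditions avoids acid at the C4–O–C4' ether and base at the two 2-(4-hydroxyphenyl) centres, so no stereocentre is touched.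

Compound list
1 | 2,3,4-trihydroxybenzaldehyde | O=Cc1ccc(O)c(O)c1O | starting material
2 | 3,4-bis(benzyloxy)-2-hydroxybenzaldehyde | O=Cc1ccc(OCc2ccccc2)c(OCc2ccccc2)c1O | intermediate
3 | 3,4-bis(benzyloxy)-2-(tert-butyldimethylsilyloxy)benzaldehyde | O=Cc1ccc(OCc2ccccc2)c(OCc2ccccc2)c1O[Si](C)(C)C(C)(C)C | intermediate
4 | ethyl (triphenylphosphoranylidene)acetate | CCOC(=O)C=P(c1ccccc1)(c1ccccc1)c1ccccc1 | starting material
5 | ethyl (E)-3-[3,4-bis(benzyloxy)-2-(tert-butyldimethylsilyloxy)phenyl]prop-2-enoate | CCOC(=O)/C=C/c1ccc(OCc2ccccc2)c(OCc2ccccc2)c1O[Si](C)(C)C(C)(C)C | intermediate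
6 | (E)-3-[3,4-bis(benzyloxy)-2-(tert-butyldimethylsilyloxy)phenyl]prop-2-en-1-ol | OC/C=C/c1ccc(OCc2ccccc2)c(OCc2ccccc2)c1O[Si](C)(C)C(C)(C)C | intermediate
7 | tert-butyl (E)-3-[3,4-bis(benzyloxy)-2-(tert-butyldimethylsilyloxy)phenyl]prop-2-en-1-yl carbonate | CC(C)(C)OC(=O)OC/C=C/c1ccc(OCc2ccccc2)c(OCc2ccccc2)c1O[Si](C)(C)C(C)(C)C | intermediate
8 | 3-fluorobenzene-1,2-diol | Oc1cccc(F)c1O | starting material
9 | 1,2-bis(benzyloxy)-3-fluorobenzene | Fc1cccc(OCc2ccccc2)c1OCc1ccccc1 | intermediate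
10 | 1-bromo-3,4-bis(benzyloxy)-2-fluorobenzene | Brc1ccc(OCc2ccccc2)c(OCc2ccccc2)c1F | intermediate
11 | (S)-4-benzyl-1,3-oxazolidin-2-one | O=C1N[C@@H](Cc2ccccc2)CO1 | starting material
12 | (benzyloxy)acetyl chloride | O=C(Cl)COCc1ccccc1 | starting material
13 | (S)-4-benzyl-3-[(benzyloxy)acetyl]-1,3-oxazolidin-2-one | O=C(COCc1ccccc1)N1[C@@H](Cc2ccccc2)COC1=O | intermediate
14 | 4-(benzyloxy)benzaldehyde | O=Cc1ccc(OCc2ccccc2)cc1 | starting material
15 | dibutylboron Z-enolate of 13 | CCCCB(CCCC)O/C(=C\OCc1ccccc1)N1[C@@H](Cc2ccccc2)COC1=O | intermediate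
16 | (S)-4-benzyl-3-[(2S,3R)-2-(benzyloxy)-3-[4-(benzyloxy)phenyl]-3-hydroxypropanoyl]-1,3-oxazolidin-2-one | O=C([C@@H](OCc1ccccc1)[C@H](O)c1ccc(OCc2ccccc2)cc1)N1[C@@H](Cc2ccccc2)COC1=O | intermediate
17 | (2S,3R)-2-(benzyloxy)-3-[4-(benzyloxy)phenyl]-3-hydroxy-N-methoxy-N-methylpropanamide | CON(C)C(=O)[C@@H](OCc1ccccc1)[C@H](O)c1ccc(OCc2ccccc2)cc1 | intermediate
18 | [3,4-bis(benzyloxy)-2-fluorophenyl]lithium | [Li]c1ccc(OCc2ccccc2)c(OCc2ccccc2)c1F | intermediate
19 | (2S,3R)-2-(benzyloxy)-1-[3,4-bis(benzyloxy)-2-fluorophenyl]-3-[4-(benzyloxy)phenyl]-3-hydroxypropan-1-one | O=C(c1ccc(OCc2ccccc2)c(OCc2ccccc2)c1F)[C@@H](OCc1ccccc1)[C@H](O)c1ccc(OCc2ccccc2)cc1 | intermediate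
20 | (1R,2S,3R)-2-(benzyloxy)-1-[3,4-bis(benzyloxy)-2-fluorophenyl]-3-[4-(benzyloxy)phenyl]propane-1,3-diol | O[C@H](c1ccc(OCc2ccccc2)c(OCc2ccccc2)c1F)[C@@H](OCc1ccccc1)[C@H](O)c1ccc(OCc2ccccc2)cc1 | intermediate
21 | (2R,3R,4R)-3,7,8-tris(benzyloxy)-2-[4-(benzyloxy)phenyl]chroman-4-ol | c1ccccc1COc1ccc([C@H]2Oc3c(ccc(OCc4ccccc4)c3OCc3ccccc3)[C@@H](O)[C@H]2OCc2ccccc2)cc1 | intermediate
22 | copper alkoxide of 21 | c1ccccc1COc1ccc([C@H]2Oc3c(ccc(OCc4ccccc4)c3OCc3ccccc3)[C@@H](O[Cu])[C@H]2OCc2ccccc2)cc1 | intermediate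
23 | (2R,3R,4R)-3,7,8-tris(benzyloxy)-2-[4-(benzyloxy)phenyl]-4-{[(1S)-1-[3,4-bis(benzyloxy)-2-(tert-butyldimethylsilyloxy)phenyl]prop-2-en-1-yl]oxy}chromane | c1ccccc1COc1ccc([C@H]2Oc3c(ccc(OCc4ccccc4)c3OCc3ccccc3)[C@@H](O[C@H](c3ccc(OCc4ccccc4)c(OCc4ccccc4)c3O[Si](C)(C)C(C)(C)C)C=C)[C@H]2OCc2ccccc2)cc1 | intermediate
24 | tert-butyldimethyl(4-vinylphenoxy)silane | C=Cc1ccc(O[Si](C)(C)C(C)(C)C)cc1 | starting material
25 | (2R,3R,4R)-3,7,8-tris(benzyloxy)-2-[4-(benzyloxy)phenyl]-4-{[(1S,2E)-1-[3,4-bis(benzyloxy)-2-(tert-butyldimethylsilyloxy)phenyl]-3-[4-(tert-butyldimethylsilyloxy)phenyl]prop-2-en-1-yl]oxy}chromane | c1ccccc1COc1ccc([C@H]2Oc3c(ccc(OCc4ccccc4)c3OCc3ccccc3)[C@@H](O[C@H](c3ccc(OCc4ccccc4)c(OCc4ccccc4)c3O[Si](C)(C)C(C)(C)C)/C=C/c3ccc(O[Si](C)(C)C(C)(C)C)cc3)[C@H]2OCc2ccccc2)cc1 | intermediate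
26 | (2R,3R,4R)-3,7,8-tris(benzyloxy)-2-[4-(benzyloxy)phenyl]-4-{[(1R,2S,3R)-1-[3,4-bis(benzyloxy)-2-(tert-butyldimethylsilyloxy)phenyl]-2,3-dihydroxy-3-[4-(tert-butyldimethylsilyloxy)phenyl]propyl]oxy}chromane | c1ccccc1COc1ccc([C@H]2Oc3c(ccc(OCc4ccccc4)c3OCc3ccccc3)[C@@H](O[C@H](c3ccc(OCc4ccccc4)c(OCc4ccccc4)c3O[Si](C)(C)C(C)(C)C)[C@@H](O)[C@H](O)c3ccc(O[Si](C)(C)C(C)(C)C)cc3)[C@H]2OCc2ccccc2)cc1 | intermediate
27 | (2R,3R,4R)-3,7,8-tris(benzyloxy)-2-[4-(benzyloxy)phenyl]-4-{(R)-[3,4-bis(benzyloxy)-2-(tert-butyldimethylsilyloxy)phenyl][(4R,5R)-2-oxo-5-[4-(tert-butyldimethylsilyloxy)phenyl]-1,3-dioxolan-4-yl]methoxy}chromane | c1ccccc1COc1ccc([C@H]2Oc3c(ccc(OCc4ccccc4)c3OCc3ccccc3)[C@@H](O[C@H](c3ccc(OCc4ccccc4)c(OCc4ccccc4)c3O[Si](C)(C)C(C)(C)C)[C@H]5OC(=O)O[C@@H]5c3ccc(O[Si](C)(C)C(C)(C)C)cc3)[C@H]2OCc2ccccc2)cc1 | intermediate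
28 | para-quinone methide formed from 27 (O1' phenoxide, O3' carbonate half-ester anion, C2' as the exocyclic carbon of a cyclohexa-2,5-dienone) | c1ccccc1COc1ccc([C@H]2Oc3c(ccc(OCc4ccccc4)c3OCc3ccccc3)[C@@H](O[C@H](c3ccc(OCc4ccccc4)c(OCc4ccccc4)c3[O-])[C@@H](OC(=O)[O-])C=C3C=CC(=O)C=C3)[C@H]2OCc2ccccc2)cc1 | intermediate
29 | (2R,3R,4R)-3,7,8-tris(benzyloxy)-2-[4-(benzyloxy)phenyl]-4-{[(2S,3R,4R)-7,8-bis(benzyloxy)-3-hydroxy-2-(4-hydroxyphenyl)chroman-4-yl]oxy}chromane | c1ccccc1COc1ccc([C@H]2Oc3c(ccc(OCc4ccccc4)c3OCc3ccccc3)[C@@H](O[C@@H]3c4ccc(OCc5ccccc5)c(OCc5ccccc5)c4O[C@@H](c4ccc(O)cc4)[C@@H]3O)[C@H]2OCc2ccccc2)cc1 | intermediate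
30 | (2R,3R,4R)-2-(4-hydroxyphenyl)-4-{[(2S,3R,4R)-3,7,8-trihydroxy-2-(4-hydroxyphenyl)chroman-4-yl]oxy}chromane-3,7,8-triol | Oc1ccc([C@H]2Oc3c(ccc(O)c3O)[C@@H](O[C@@H]3c4ccc(O)c(O)c4O[C@@H](c4ccc(O)cc4)[C@@H]3O)[C@H]2O)cc1 | target

Total step count: 19 steps.
Longest linear sequence: 12 steps (11 and 12 → 13 → 16 → 17 → 19 → 20 → 21 → 23 → 25 → 26 → 27 → 29 → 30).

The three steps most likely to fail

1. Step 18 (key step). What may go wrong: the quinone methide may be diverted before O1' is free (hydration by residual water, oligomerisation), or the equilibrium at C2' may not favour the trans ring strongly enough. Fallback (kinetic, invertive closure in a series whose ring B' is benzylated, so no quinone methide can form; it sets out from 23 and comes back at 30): cross-metathesis of 23 with commercial 1-(benzyloxy)-4-vinylbenzene under the conditions of step 15 would give the E-alkene with benzylated ring B' F1. Dihydroxylation as in step 16 would give the (1R,2S,3R)-diol F2. Bu4NF/AcOH in THF would free only O1' and give the phenol diol F3. PPh3 and diisopropyl azodicarboxylate in THF at 0 °C should activate the less hindered benzylic C2' hydroxyl, which O1' displaces with inversion (Mitsunobu cyclisation, the known way from syn-1,3-diarylpropane-1,2-diols to 2,3-trans flavan-3-ols), giving the hepta-O-benzyl dimer with free 3'-hydroxyl F4. Hydrogenolysis as in step 19 then returns to the route at 30.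

2. Step 14. What may go wrong: slow attack of the hindered secondary copper alkoxide on the allyl–iridium intermediate, so that silyl transfer from O1' to the alkoxide, linear ether formation or catalyst decay take over; the ortho silyloxy group may also erode facial control. Fallback (oxocarbenium route under substrate control with separation; it sets out from 21 and 3 and comes back at 25): silylation of 21 (Me3SiCl, imidazole) would give the trimethylsilyl ether of 21 F5. Commercial 1-[4-(tert-butyldimethylsilyloxy)phenyl]ethanone with Me3SiOTf/Et3N would give the enol silane F6. Me3SiOTf-catalysed three-component coupling of 3, F5 and F6 in CH2Cl2 at −78 °C (Mukaiyama-type addition to the oxocarbenium ion formed from the aldehyde and the silyl ether) should give the β-alkoxy ketone F7, whose C4' epimers would be separated. NaBH4 reduction would give the alcohol F8 as a C3 mixture, and dehydration with the Burgess reagent towards the methylene group returns to the route at 25.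

3. Step 13. What may go wrong: sluggish substitution at the electron-rich fluoroarene, so that prolonged heating of the dialkoxide with strong base leads to decomposition or benzyl ether cleavage. Fallback (carbonyl-activated substitution before the reduction; it sets out from 19 and comes back at 21): K2CO3 in DMF at rt should close ring C on the ortho-fluoro ketone and give the 2,3-cis flavan-4-one F9, the reaction being stopped before base can epimerise C3. NaBH4 in MeOH/THF at −40 °C should then deliver hydride axially, anti to the axial 3-benzyloxy group, and return to the route at 21.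

Further compounds
F1 | step 18 | (2R,3R,4R)-3,7,8-tris(benzyloxy)-2-[4-(benzyloxy)phenyl]-4-{[(1S,2E)-3-[4-(benzyloxy)phenyl]-1-[3,4-bis(benzyloxy)-2-(tert-butyldimethylsilyloxy)phenyl]prop-2-en-1-yl]oxy}chromane | c1ccccc1COc1ccc([C@H]2Oc3c(ccc(OCc4ccccc4)c3OCc3ccccc3)[C@@H](O[C@H](c3ccc(OCc4ccccc4)c(OCc4ccccc4)c3O[Si](C)(C)C(C)(C)C)/C=C/c3ccc(OCc4ccccc4)cc3)[C@H]2OCc2ccccc2)cc1
F2 | step 18 | (2R,3R,4R)-3,7,8-tris(benzyloxy)-2-[4-(benzyloxy)phenyl]-4-{[(1R,2S,3R)-3-[4-(benzyloxy)phenyl]-1-[3,4-bis(benzyloxy)-2-(tert-butyldimethylsilyloxy)phenyl]-2,3-dihydroxypropyl]oxy}chromane | c1ccccc1COc1ccc([C@H]2Oc3c(ccc(OCc4ccccc4)c3OCc3ccccc3)[C@@H](O[C@H](c3ccc(OCc4ccccc4)c(OCc4ccccc4)c3O[Si](C)(C)C(C)(C)C)[C@@H](O)[C@H](O)c3ccc(OCc4ccccc4)cc3)[C@H]2OCc2ccccc2)cc1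
F3 | step 18 | (2R,3R,4R)-3,7,8-tris(benzyloxy)-2-[4-(benzyloxy)phenyl]-4-{[(1R,2S,3R)-3-[4-(benzyloxy)phenyl]-1-[3,4-bis(benzyloxy)-2-hydroxyphenyl]-2,3-dihydroxypropyl]oxy}chromane | c1ccccc1COc1ccc([C@H]2Oc3c(ccc(OCc4ccccc4)c3OCc3ccccc3)[C@@H](O[C@H](c3ccc(OCc4ccccc4)c(OCc4ccccc4)c3O)[C@@H](O)[C@H](O)c3ccc(OCc4ccccc4)cc3)[C@H]2OCc2ccccc2)cc1
F4 | step 18 | (2R,3R,4R)-3,7,8-tris(benzyloxy)-2-[4-(benzyloxy)phenyl]-4-{[(2S,3R,4R)-7,8-bis(benzyloxy)-2-[4-(benzyloxy)phenyl]-3-hydroxychroman-4-yl]oxy}chromane | c1ccccc1COc1ccc([C@H]2Oc3c(ccc(OCc4ccccc4)c3OCc3ccccc3)[C@@H](O[C@@H]3c4ccc(OCc5ccccc5)c(OCc5ccccc5)c4O[C@@H](c4ccc(OCc5ccccc5)cc4)[C@@H]3O)[C@H]2OCc2ccccc2)cc1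
F5 | step 14 | (2R,3S,4R)-3,7,8-tris(benzyloxy)-2-[4-(benzyloxy)phenyl]-4-(trimethylsilyloxy)chromane | c1ccccc1COc1ccc([C@H]2Oc3c(ccc(OCc4ccccc4)c3OCc3ccccc3)[C@@H](O[Si](C)(C)C)[C@H]2OCc2ccccc2)cc1
F6 | step 14 | tert-butyldimethyl{4-[1-(trimethylsilyloxy)ethenyl]phenoxy}silane | C=C(O[Si](C)(C)C)c1ccc(O[Si](C)(C)C(C)(C)C)cc1
F7 | step 14 | (2R,3R,4R)-3,7,8-tris(benzyloxy)-2-[4-(benzyloxy)phenyl]-4-{[(1S)-1-[3,4-bis(benzyloxy)-2-(tert-butyldimethylsilyloxy)phenyl]-3-oxo-3-[4-(tert-butyldimethylsilyloxy)phenyl]propyl]oxy}chromane | c1ccccc1COc1ccc([C@H]2Oc3c(ccc(OCc4ccccc4)c3OCc3ccccc3)[C@@H](O[C@H](c3ccc(OCc4ccccc4)c(OCc4ccccc4)c3O[Si](C)(C)C(C)(C)C)CC(=O)c3ccc(O[Si](C)(C)C(C)(C)C)cc3)[C@H]2OCc2ccccc2)cc1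
F8 | step 14 | (2R,3R,4R)-3,7,8-tris(benzyloxy)-2-[4-(benzyloxy)phenyl]-4-{[(1S)-1-[3,4-bis(benzyloxy)-2-(tert-butyldimethylsilyloxy)phenyl]-3-hydroxy-3-[4-(tert-butyldimethylsilyloxy)phenyl]propyl]oxy}chromane (C3 epimers of the propyl chain) | c1ccccc1COc1ccc([C@H]2Oc3c(ccc(OCc4ccccc4)c3OCc3ccccc3)[C@@H](O[C@H](c3ccc(OCc4ccccc4)c(OCc4ccccc4)c3O[Si](C)(C)C(C)(C)C)CC(O)c3ccc(O[Si](C)(C)C(C)(C)C)cc3)[C@H]2OCc2ccccc2)cc1
F9 | step 13 | (2R,3S)-3,7,8-tris(benzyloxy)-2-[4-(benzyloxy)phenyl]chroman-4-one | c1ccccc1COc1ccc([C@H]2Oc3c(ccc(OCc4ccccc4)c3OCc3ccccc3)C(=O)[C@H]2OCc2ccccc2)cc1
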